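**Retrosynthetic overview**

1. Numbering used below: decalin C1 (CH that carries the oxolane), C2, C3, C4 (C–N), C4a, C5, C6, C7 (=C–CH3), C8, C8a; oxolane O1', C2' (quaternary, CH3), C3', C4', C5' (CH–CMe2N).
2. Target ⇐ cis-decalone 21: C4 (N, CH3) by axial CH3 addition to an N-sulfinyl ketimine; the side-chain nitrogen from a tertiary nitrile by hydration and Hofmann rearrangement.
3. 21 ⇐ trienone 20 by intramolecular Diels–Alder reaction: rings A and B close together (the last rings formed), with C8a and C4a relayed from C1.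
4. 20 ⇐ butenolide 10: the furanone ring, present from the first step, is turned into the oxolane (C5' relayed from C2'); its two arms become the diene and the enone.
5. 10 ⇐ enal 8 + silyloxyfuran 2 across C1–C2'. The feature that allows this: the O- and CH3-bearing quaternary C2' is the γ-carbon of a γ-methylbutenolide dienolate, and C1 lies β to ring-B carbon C3, which can be carried as an aldehyde carbon; an amine catalyst sets C1 and C2' together.

Key step: step 5

Assumption: the silyloxy-bearing carbon of the diene arm (future C8) is carried as both epimers from racemic 5; it becomes sp2 in step 11, so the mixture has no consequence.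

**Route**

Step 1
Reactants: 1 α-angelica lactone
Product: 2 5-methyl-2-(trimethylsilyloxy)furan
Conditions: TMSOTf, Et3N, Et2O, 0 °C
Reagents that add atoms: trimethylsilyl trifluoromethanesulfonate, C[Si](C)(C)OS(=O)(=O)C(F)(F)F
Why: Soft enolisation of the β,γ-unsaturated lactone and O-silylation should give the aromatic silyl dienol ether (silyl enol ether formation).

Step 2
Reactants: 3 methacrolein; 4 allylmagnesium bromide
Product: 5 rac-2-methylhexa-1,5-dien-3-ol
Conditions: Et2O, −78 → 0 °C; aq NH4Cl
Reagents that add atoms: none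
Why: Grignard 1,2-addition to the enal carbonyl; the carbinol centre is racemic and is erased in step 11.

Step 3
Reactants: 5 rac-2-methylhexa-1,5-dien-3-ol
Product: 6 TBS ether of 5
Conditions: TBSCl, imidazole, DMF, rt
Reagents that add atoms: tert-butyldimethylsilyl chloride, CC(C)(C)[Si](C)(C)Cl
Why: Standard O-silylation of a secondary alcohol, giving a group that survives base, hydride and brief Lewis acid.

Step 4
Reactants: 6 TBS ether of 5; 7 (E)-crotonaldehyde (excess)
Product: 8 rac-(2E)-5-(tert-butyldimethylsilyloxy)-6-methylhepta-2,6-dienal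
Conditions: [1,3-bis(2,4,6-trimethylphenyl)imidazolidin-2-ylidene]dichloro(2-isopropoxybenzylidene)ruthenium (3 mol %), CH2Cl2, 40 °C
Reagents that add atoms: none
Why: Olefin cross-metathesis in which only the monosubstituted alkene reacts, the 1,1-disubstituted alkene next to the silyloxy carbon being inert, and the (E)-enal is the expected isomer.

Step 5
Reactants: 2 5-methyl-2-(trimethylsilyloxy)furan; 8 rac-(2E)-5-(tert-butyldimethylsilyloxy)-6-methylhepta-2,6-dienal
Product: 10 butenolide alcohol, via aldehyde 9 (not isolated)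
Conditions: (2R,5R)-5-benzyl-2-tert-butyl-3-methylimidazolidin-4-one (20 mol %), 2,4-dinitrobenzoic acid (20 mol %), CH2Cl2, H2O (2 equiv), −70 °C; then NaBH4, EtOH, −70 → 0 °C
Reagents that add atoms: none
Why: The enal condenses with the imidazolidinone to an (E)-iminium ion whose benzyl group shields one face; the silyloxyfuran attacks C1 (the enal β-carbon) through its C5 (the future C2') in an open transition state, the added water hydrolyses the enamine and takes up the silyl group, and NaBH4 then reduces the aldehyde in the same flask. The closest known reaction type is the imidazolidinone-catalysed Mukaiyama–Michael addition of 5-methyl-2-silyloxyfurans to β-alkyl enals, which gives γ-butenolides with an oxygen-bearing quaternary centre. No ring is closed; the furan becomes the butenolide ring that later is the oxolane. C1 is set by the catalyst (attack on the unshielded iminium face, expected 3S in 9 with the (2R,5R)-catalyst) and C2' by the topicity of the open transition state, in which the β-alkyl chain lies next to the ring oxygen and away from the furan methyl group (syn adduct, 2R in 9). The step needs 1,4- over 1,2-addition (secured by iminium activation with a hindered amine), γ- over α-attack of the dienol ether (inherent to 2-silyloxyfurans) and syn diastereoselection (secured by the unbranched β-CH2 of the chain); the remote silyloxy centre should play no role.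

Step 6
Reactants: 10 butenolide alcohol
Product: 11 saturated γ-lactone alcohol
Conditions: Cu(OAc)2·H2O (5 mol %), rac-BINAP (5 mol %), (EtO)2MeSiH, t-BuOH, toluene, rt; aq NH4F
Reagents that add atoms: none
Why: Copper hydride conjugate reduction of the β-unsubstituted butenolide, which leaves the isolated alkene, the silyl ether and both stereocentres untouched.

Step 7
Reactants: 11 saturated γ-lactone alcohol; 12 isobutyronitrile
Product: 13 cyano lactol
Conditions: 12, LDA, THF, −78 °C; then 11, −78 → −40 °C; aq NH4Cl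
Reagents that add atoms: none
Why: Claisen-type acylation of lithiated isobutyronitrile by the lactone; the tetrahedral lithium alkoxide persists at low temperature so that only one anion adds, and the non-enolisable β-ketonitrile is obtained as its lactol (the free hydroxyl costs one extra equivalent of anion).

Step 8
Reactants: 13 cyano lactol
Product: 14 iodo lactol
Conditions: I2, PPh3, imidazole, CH2Cl2, 0 °C
Reagents that add atoms: iodine, II
Why: Appel iodination is selective for the primary alcohol, the hindered tertiary anomeric hydroxyl being unreactive, and it removes the hydroxyl that could otherwise trap the oxocarbenium ion of step 9.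

Step 9
Reactants: 14 iodo lactol
Product: 15 oxolane nitrile iodide
Conditions: Et3SiH, BF3·OEt2, CH2Cl2, −78 → −30 °C
Reagents that add atoms: none
Why: Ionic hydrogenation: the lactol ionises to a cyclic oxocarbenium ion and hydride should enter C5' anti to the larger C2' substituent (the C1 branch, not CH3), which places the cyanoisopropyl group cis to the C1 branch; partial loss of the silyl ether would not matter because step 10 removes it.

Step 10
Reactants: 15 oxolane nitrile iodide
Product: 16 allylic alcohol
Conditions: HF·pyridine, pyridine, THF, 0 °C → rt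
Reagents that add atoms: none
Why: Fluoride-mediated desilylation under mildly acidic conditions that the primary iodide and the nitrile tolerate.

Step 11
Reactants: 16 allylic alcohol
Product: 17 (E)-diene iodide
Conditions: methyl N-(triethylammoniosulfonyl)carbamate (inner salt), toluene, 70 °C
Reagents that add atoms: none
Why: Syn-elimination through the sulfamate ester (Burgess dehydration) can only take a hydrogen from the CH2 next to C1 and should give the conjugated (E)-diene with the large groups anti.

Step 12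
Reactants: 17 (E)-diene iodide; 18 acryloyl chloride
Product: 21 cis-decalone nitrile, via alkylzinc iodide 19 (not isolated), via trienone 20 (not isolated)
Conditions: Zn dust (activated), LiCl, THF, 35 °C; then Pd(PPh3)4 (5 mol %), 18, 0 °C; then 50 °C (BHT)
Reagents that add atoms: none
Why: Zinc insertion and Negishi acylation give the 1,7,9-decatrien-3-one, which should undergo intramolecular Diels–Alder reaction on warming: the tether carbonyl takes the endo position (cis ring fusion, as known for 6-substituted decatrienones in cadinane synthesis) and allylic strain at C1 turns the diene face anti to the oxolane towards the dienophile, so C8a and C4a are relayed from C1.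

Step 13
Reactants: 21 cis-decalone nitrile; 22 (R)-2-methylpropane-2-sulfinamide
Product: 23 N-sulfinyl ketimine
Conditions: Ti(OEt)4, THF, 60 °C
Reagents that add atoms: none
Why: Titanium-mediated condensation of the ketone with the sulfinamide should give the (E)-ketimine with the sulfinyl group syn to C3H2; no stereocentre is meant to change.

Step 14
Reactants: 23 N-sulfinyl ketimine
Product: 24 sulfinamide
Conditions: AlMe3, toluene, −78 °C; then MeLi, −78 °C
Reagents that add atoms: methyllithium, [Li]C
Why: 1,2-Addition of methyllithium to the aluminium-activated sulfinyl ketimine: CH3 should enter the axial, convex face of ring B (anti to the axial C5 at C4a), leaving nitrogen equatorial, and the (R)-sulfinyl group delivers the nucleophile to the same face through a six-membered O–metal chelate (matched pair), while the hindered tertiary nitrile is inert at this temperature.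

Step 15
Reactants: 24 sulfinamide
Product: 26 formamide nitrile, via amine 25 (not isolated)
Conditions: HCl (dioxane), MeOH, 0 °C; concentrate; then acetic formic anhydride, Et3N, CH2Cl2, 0 °C
Reagents that add atoms: acetic formic anhydride, CC(=O)OC=O
Why: Acidic methanolysis cleaves the N–S bond and the liberated α-tertiary amine is N-formylated by the mixed anhydride (acyl substitution at the formyl carbon).

Step 16
Reactants: 26 formamide nitrile
Product: 27 primary amide
Conditions: [PtH{(PMe2O)2H}(PMe2OH)] (5 mol %), EtOH–H2O 4:1, 80 °C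
Reagents that add atoms: water, O
Why: Platinum-catalysed hydration of the hindered tertiary nitrile under neutral conditions, which leaves the formamide and the trisubstituted alkene alone.

Step 17
Reactants: 27 primary amide
Product: 30 target bisformamide, via isocyanate 28 (not isolated), via amine 29 (not isolated)
Conditions: PhI(OCOCF3)2, MeCN–H2O 1:1, rt; concentrate; then acetic formic anhydride, Et3N, CH2Cl2, 0 °C
Reagents that add atoms: acetic formic anhydride, CC(=O)OC=O
Why: Iodine(III)-mediated Hofmann rearrangement converts the amide through the isocyanate into the α-tertiary amine (the migrating carbon is not stereogenic), which is formylated as in step 15.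

**Compound list**

1 | α-angelica lactone (5-methylfuran-2(3H)-one) | CC1=CCC(=O)O1 | starting material
2 | 5-methyl-2-(trimethylsilyloxy)furan | Cc1ccc(O[Si](C)(C)C)o1 | intermediate
3 | methacrolein (2-methylprop-2-enal) | CC(=C)C=O | starting material
4 | allylmagnesium bromide | C=CC[Mg]Br | starting material
5 | rac-2-methylhexa-1,5-dien-3-ol | C=CCC(O)C(C)=C | intermediate
6 | rac-tert-butyldimethyl[(2-methylhexa-1,5-dien-3-yl)oxy]silane | C=CCC(O[Si](C)(C)C(C)(C)C)C(C)=C | intermediate
7 | (E)-crotonaldehyde | C/C=C/C=O | starting material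
8 | rac-(2E)-5-(tert-butyldimethylsilyloxy)-6-methylhepta-2,6-dienal | C=C(C)C(O[Si](C)(C)C(C)(C)C)C/C=C/C=O | intermediate
9 | (3S)-5-(tert-butyldimethylsilyloxy)-6-methyl-3-[(2R)-2-methyl-5-oxo-2,5-dihydrofuran-2-yl]hept-6-enal (both C5 epimers) | C=C(C)C(O[Si](C)(C)C(C)(C)C)C[C@H]([C@]1(C)C=CC(=O)O1)CC=O | intermediate
10 | (5R)-5-[(3R)-5-(tert-butyldimethylsilyloxy)-1-hydroxy-6-methylhept-6-en-3-yl]-5-methylfuran-2(5H)-one (both epimers at the silyloxy carbon) | C=C(C)C(O[Si](C)(C)C(C)(C)C)C[C@H]([C@]1(C)C=CC(=O)O1)CCO | intermediate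
11 | (5S)-5-[(3R)-5-(tert-butyldimethylsilyloxy)-1-hydroxy-6-methylhept-6-en-3-yl]-5-methyldihydrofuran-2(3H)-one | C=C(C)C(O[Si](C)(C)C(C)(C)C)C[C@H]([C@]1(C)CCC(=O)O1)CCO | intermediate
12 | isobutyronitrile | CC(C)C#N | starting material
13 | 2-[(5S)-2-hydroxy-5-[(3R)-5-(tert-butyldimethylsilyloxy)-1-hydroxy-6-methylhept-6-en-3-yl]-5-methyloxolan-2-yl]-2-methylpropanenitrile (lactol, both anomers) | C=C(C)C(O[Si](C)(C)C(C)(C)C)C[C@H]([C@]1(C)CCC(O)(C(C)(C)C#N)O1)CCO | intermediate
14 | 2-[(5S)-2-hydroxy-5-[(3S)-5-(tert-butyldimethylsilyloxy)-1-iodo-6-methylhept-6-en-3-yl]-5-methyloxolan-2-yl]-2-methylpropanenitrile (both anomers) | C=C(C)C(O[Si](C)(C)C(C)(C)C)C[C@H]([C@]1(C)CCC(O)(C(C)(C)C#N)O1)CCI | intermediate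
15 | 2-[(2R,5S)-5-[(3S)-5-(tert-butyldimethylsilyloxy)-1-iodo-6-methylhept-6-en-3-yl]-5-methyloxolan-2-yl]-2-methylpropanenitrile | C=C(C)C(O[Si](C)(C)C(C)(C)C)C[C@H]([C@]1(C)CC[C@H](C(C)(C)C#N)O1)CCI | intermediate
16 | 2-[(2R,5S)-5-[(3S)-5-hydroxy-1-iodo-6-methylhept-6-en-3-yl]-5-methyloxolan-2-yl]-2-methylpropanenitrile | C=C(C)C(O)C[C@H]([C@]1(C)CC[C@H](C(C)(C)C#N)O1)CCI | intermediate
17 | 2-[(2R,5S)-5-[(3R,4E)-1-iodo-6-methylhepta-4,6-dien-3-yl]-5-methyloxolan-2-yl]-2-methylpropanenitrile | C=C(C)/C=C/[C@H]([C@]1(C)CC[C@H](C(C)(C)C#N)O1)CCI | intermediate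
18 | acryloyl chloride | C=CC(=O)Cl | starting material
19 | [(3R,4E)-3-[(2S,5R)-5-(2-cyanopropan-2-yl)-2-methyloxolan-2-yl]-6-methylhepta-4,6-dien-1-yl]zinc iodide | C=C(C)/C=C/[C@H]([C@]1(C)CC[C@H](C(C)(C)C#N)O1)CC[Zn]I | intermediate
20 | 2-methyl-2-[(2R,5S)-5-methyl-5-[(3E,5R)-2-methyl-8-oxodeca-1,3,9-trien-5-yl]oxolan-2-yl]propanenitrile | C=C(C)/C=C/[C@H]([C@]1(C)CC[C@H](C(C)(C)C#N)O1)CCC(=O)C=C | intermediate
21 | 2-methyl-2-[(2R,5S)-5-methyl-5-[(1R,4aS,8aS)-7-methyl-4-oxo-1,2,3,4,4a,5,6,8a-octahydronaphthalen-1-yl]oxolan-2-yl]propanenitrile (cis-fused) | CC1=C[C@H]2[C@H]([C@]3(C)CC[C@H](C(C)(C)C#N)O3)CCC(=O)[C@H]2CC1 | intermediate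
22 | (R)-2-methylpropane-2-sulfinamide | CC(C)(C)[S@@](=O)N | starting material
23 | (E)-N-[(R)-tert-butanesulfinyl] ketimine of 21 (C4=N, sulfinyl group syn to C3H2; 1R,4aS,8aR) | CC1=C[C@H]2[C@H]([C@]3(C)CC[C@H](C(C)(C)C#N)O3)CC/C(=N\[S@](=O)C(C)(C)C)[C@H]2CC1 | intermediate
24 | (R)-N-[(1R,4R,4aS,8aR)-1-[(2S,5R)-5-(2-cyanopropan-2-yl)-2-methyloxolan-2-yl]-4,7-dimethyl-1,2,3,4,4a,5,6,8a-octahydronaphthalen-4-yl]-2-methylpropane-2-sulfinamide (overview numbering) | CC1=C[C@H]2[C@H]([C@]3(C)CC[C@H](C(C)(C)C#N)O3)CC[C@@](C)(N[S@](=O)C(C)(C)C)[C@H]2CC1 | intermediate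
25 | 2-[(2R,5S)-5-[(1R,4R,4aS,8aR)-4-amino-4,7-dimethyl-1,2,3,4,4a,5,6,8a-octahydronaphthalen-1-yl]-5-methyloxolan-2-yl]-2-methylpropanenitrile (formed as hydrochloride) | CC1=C[C@H]2[C@H]([C@]3(C)CC[C@H](C(C)(C)C#N)O3)CC[C@@](C)(N)[C@H]2CC1 | intermediate
26 | N-[(1R,4R,4aS,8aR)-1-[(2S,5R)-5-(2-cyanopropan-2-yl)-2-methyloxolan-2-yl]-4,7-dimethyl-1,2,3,4,4a,5,6,8a-octahydronaphthalen-4-yl]formamide | CC1=C[C@H]2[C@H]([C@]3(C)CC[C@H](C(C)(C)C#N)O3)CC[C@@](C)(NC=O)[C@H]2CC1 | intermediate
27 | 2-[(2R,5S)-5-[(1R,4R,4aS,8aR)-4-formamido-4,7-dimethyl-1,2,3,4,4a,5,6,8a-octahydronaphthalen-1-yl]-5-methyloxolan-2-yl]-2-methylpropanamide | CC1=C[C@H]2[C@H]([C@]3(C)CC[C@H](C(C)(C)C(N)=O)O3)CC[C@@](C)(NC=O)[C@H]2CC1 | intermediate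
28 | N-[(1R,4R,4aS,8aR)-1-[(2S,5R)-5-(2-isocyanatopropan-2-yl)-2-methyloxolan-2-yl]-4,7-dimethyl-1,2,3,4,4a,5,6,8a-octahydronaphthalen-4-yl]formamide | CC1=C[C@H]2[C@H]([C@]3(C)CC[C@H](C(C)(C)N=C=O)O3)CC[C@@](C)(NC=O)[C@H]2CC1 | intermediate
29 | N-[(1R,4R,4aS,8aR)-1-[(2S,5R)-5-(2-aminopropan-2-yl)-2-methyloxolan-2-yl]-4,7-dimethyl-1,2,3,4,4a,5,6,8a-octahydronaphthalen-4-yl]formamide | CC1=C[C@H]2[C@H]([C@]3(C)CC[C@H](C(C)(C)N)O3)CC[C@@](C)(NC=O)[C@H]2CC1 | intermediate
30 | N-[(1R,4R,4aS,8aR)-1-[(2S,5R)-5-(2-formamidopropan-2-yl)-2-methyloxolan-2-yl]-4,7-dimethyl-1,2,3,4,4a,5,6,8a-octahydronaphthalen-4-yl]formamide (overview numbering) | CC1=C[C@H]2[C@H]([C@]3(C)CC[C@H](C(C)(C)NC=O)O3)CC[C@@](C)(NC=O)[C@H]2CC1 | target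

**Step count and risks**

Total step count: 17. Longest linear sequence: 16 steps (steps 2–17, from methacrolein and allylmagnesium bromide).

Steps most likely to fail:

Step 5. What may go wrong: loss of syn diastereoselection or of facial control at C1 because of the δ-silyloxy chain, or γ-deprotonation of the iminium ion (dienamine formation) that drains the enal.

Step 9. What may go wrong: hydride delivery to the wrong face of the oxocarbenium ion (the two C2' substituents, CH3 and the C1 branch, may not be told apart in the expected sense), which would give the 2',5'-trans oxolane. Fallback: set out from 11 and form the C5'–H and C5'–C bonds in the opposite order, so that the same facial bias gives the opposite relative configuration. DIBAL-H at −78 °C gives the lactol F1 and acetylation of both hydroxyl groups (Ac2O, pyridine, DMAP) gives the diacetate F2. TMSOTf-promoted substitution of the anomeric acetate by N-(tert-butyldimethylsilyl)dimethylketene imine then forms the C5'–C bond last and gives the nitrile acetate F3. Methanolysis (K2CO3, MeOH) gives the nitrile alcohol F4, and Appel iodination comes back to the route at 15.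

Step 13. What may go wrong: epimerisation of C4a (α to the ketone and to the ketimine) towards the more stable trans-decalin during the hot titanium-mediated condensation, or incomplete condensation at the hindered ketone. Fallback: set out from 21. Buffered oximation (NH2OH·HCl, NaOAc, MeOH, rt) gives the oxime F5. Ph2PCl and Et3N at −40 °C → rt give the N-diphenylphosphinoyl ketimine F6 by O-phosphinylation and rearrangement. MeMgBr with CeCl3 at −78 °C should add from the same axial face to give the phosphinamide F7. HCl in MeOH cleaves the P–N bond and comes back to the route at amine 25, which is formylated as in step 15.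

Further compounds
F1 | step 9 | (5S)-5-[(3R)-5-(tert-butyldimethylsilyloxy)-1-hydroxy-6-methylhept-6-en-3-yl]-5-methyloxolan-2-ol (both anomers) | C=C(C)C(O[Si](C)(C)C(C)(C)C)C[C@H]([C@]1(C)CCC(O)O1)CCO
F2 | step 9 | diacetate of F1 (anomeric and primary acetate) | C=C(C)C(O[Si](C)(C)C(C)(C)C)C[C@H]([C@]1(C)CCC(OC(C)=O)O1)CCOC(C)=O
F3 | step 9 | (3R)-5-(tert-butyldimethylsilyloxy)-3-[(2S,5R)-5-(2-cyanopropan-2-yl)-2-methyloxolan-2-yl]-6-methylhept-6-en-1-yl acetate | C=C(C)C(O[Si](C)(C)C(C)(C)C)C[C@H]([C@]1(C)CC[C@H](C(C)(C)C#N)O1)CCOC(C)=O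
F4 | step 9 | 2-[(2R,5S)-5-[(3R)-5-(tert-butyldimethylsilyloxy)-1-hydroxy-6-methylhept-6-en-3-yl]-5-methyloxolan-2-yl]-2-methylpropanenitrile | C=C(C)C(O[Si](C)(C)C(C)(C)C)C[C@H]([C@]1(C)CC[C@H](C(C)(C)C#N)O1)CCO
F5 | step 13 | oxime of 21 (C4=N–OH) | CC1=C[C@H]2[C@H]([C@]3(C)CC[C@H](C(C)(C)C#N)O3)CCC(=NO)[C@H]2CC1
F6 | step 13 | N-diphenylphosphinoyl ketimine of 21 | CC1=C[C@H]2[C@H]([C@]3(C)CC[C@H](C(C)(C)C#N)O3)CCC(=NP(=O)(c4ccccc4)c5ccccc5)[C@H]2CC1
F7 | step 13 | N-[(1R,4R,4aS,8aR)-1-[(2S,5R)-5-(2-cyanopropan-2-yl)-2-methyloxolan-2-yl]-4,7-dimethyl-1,2,3,4,4a,5,6,8a-octahydronaphthalen-4-yl]-P,P-diphenylphosphinic amide | CC1=C[C@H]2[C@H]([C@]3(C)CC[C@H](C(C)(C)C#N)O3)CC[C@@](C)(NP(=O)(c4ccccc4)c5ccccc5)[C@H]2CC1
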